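**Retrosynthetic overview**

1. Target 16 comes from 15 by hydrogenolysis of four benzyl groups; the C2–OH of 15 comes with retention from the C2–B bond of 14, which arises from chromone 13 by a ligand-controlled copper-boryl addition to C2=C3 (a formal asymmetric hydration).
2. Chromone acid 12 is cut through C3–C2 and O1–C8a into fluoro ketone 6 (ring A with C4, C3 and fluorine on C8a) and arylacetate 10 (C2 with its carbonyl oxygen, the CH2 and ring D). One Claisen/SNAr cascade makes both bonds and closes ring C, the only ring that is built; rings A and D are bought.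
3. Enabling feature: C3 is the methylene between the C4 aryl ketone and the C2 hemiketal carbon (a masked 1,3-diketone), and C8a is the ring A carbon ortho to the C4 carbonyl. The ketone enolate can therefore take C2 as an acyl carbon while the same carbonyl activates a C8a–F bond for displacement by the C2 oxygen.
4. 6 comes from 3-bromo-5-fluorophenol (benzylation, Kumada coupling, para-bromination, acylation); 10 comes from methyl 2-(3,5-dihydroxyphenyl)acetate (benzylation, Vilsmeier–Haack formylation, Pinnick oxidation).

Key step: step 8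

Assumption: the C2 hemiketal of the 2-hydroxychroman-4-one is taken to keep its configuration in neutral, aprotic medium at or below 20 °C (it can racemise only by ring opening to the 1,3-diketone), so C2 is carried as a C–B bond and the free hemiketal is exposed only in the last two steps.

**Route**

Step 1
Reactants: 1 3-bromo-5-fluorophenol
Product: 2 1-(benzyloxy)-3-bromo-5-fluorobenzene
Conditions: BnBr (1.1 equiv), K2CO3, DMF, 20 °C
Reagents that add atoms: benzyl bromide, BrCc1ccccc1
Why: Williamson ether synthesis, in which the phenoxide formed with K2CO3 is alkylated by benzyl bromide to give a protecting group that can be removed by neutral hydrogenolysis at the end.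

Step 2
Reactants: 2 1-(benzyloxy)-3-bromo-5-fluorobenzene
Product: 3 1-(benzyloxy)-3-fluoro-5-heptylbenzene
Conditions: n-C7H15MgBr (1.3 equiv), PdCl2(dppf) (3 mol%), THF, 0 → 20 °C
Reagents that add atoms: n-heptylmagnesium bromide, CCCCCCC[Mg]Br
Why: Kumada coupling, in which zerovalent palladium inserts only into the C–Br bond (C–F and the benzyl ether are inert) and the wide-bite-angle diphosphine favours reductive elimination of the primary alkyl over β-hydride elimination.

Step 3
Reactants: 3 1-(benzyloxy)-3-fluoro-5-heptylbenzene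
Product: 4 5-(benzyloxy)-2-bromo-1-fluoro-3-heptylbenzene
Conditions: NBS (1.05 equiv), MeCN, 0 → 20 °C, dark
Reagents that add atoms: N-bromosuccinimide, O=C1CCC(=O)N1Br
Why: Electrophilic aromatic bromination, which in acetonitrile should go para to the alkoxy group (the position between fluorine and heptyl, also ortho to both), while polar, dark conditions suppress benzylic radical bromination.

Step 4
Reactants: 4 5-(benzyloxy)-2-bromo-1-fluoro-3-heptylbenzene
Product: 6 1-[4-(benzyloxy)-2-fluoro-6-heptylphenyl]ethan-1-one, via aryllithium 5 (not isolated)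
Conditions: n-BuLi (1.05 equiv), THF, −78 °C; then MeC(O)N(OMe)Me, −78 → 0 °C; aq NH4Cl
Reagents that add atoms: N-methoxy-N-methylacetamide, CC(=O)N(C)OC; n-butyllithium, [Li]CCCC (supplies only the lithium of 5)
Why: Bromine–lithium exchange at −78 °C (below the temperature at which the ortho-fluoro aryllithium would lose LiF to an aryne) gives 5, which is acylated once because the chelated tetrahedral adduct of the N-methoxy-N-methylamide survives until work-up (Weinreb ketone synthesis).

Step 5
Reactants: 7 methyl 2-(3,5-dihydroxyphenyl)acetate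
Product: 8 methyl 2-[3,5-bis(benzyloxy)phenyl]acetate
Conditions: BnBr (2.3 equiv), K2CO3, acetone, reflux
Reagents that add atoms: benzyl bromide, BrCc1ccccc1
Why: Williamson ether synthesis of both phenols, with a carbonate base too weak to deprotonate the arylacetate methylene.

Step 6
Reactants: 8 methyl 2-[3,5-bis(benzyloxy)phenyl]acetate
Product: 9 methyl 2-[3,5-bis(benzyloxy)-2-formylphenyl]acetate
Conditions: POCl3, DMF, 0 → 60 °C; then H2O
Reagents that add atoms: N,N-dimethylformamide, CN(C)C=O (formyl carbon); water, O (aldehyde oxygen, on hydrolysis)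
Why: Vilsmeier–Haack formylation, in which the chloroiminium ion should attack the ring carbon that is para to one benzyloxy group and ortho to the other (two equivalent sites) rather than the more hindered carbon between the two ethers, and the iminium salt is hydrolysed on work-up.

Step 7
Reactants: 9 methyl 2-[3,5-bis(benzyloxy)-2-formylphenyl]acetate
Product: 10 2,4-bis(benzyloxy)-6-(2-methoxy-2-oxoethyl)benzoic acid
Conditions: NaClO2, NaH2PO4, 2-methyl-2-butene, t-BuOH/H2O, 20 °C
Reagents that add atoms: sodium chlorite, [Na+].[O-]Cl=O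
Why: Pinnick oxidation converts the aldehyde into the acid without touching the ester or the benzyl ethers, and the alkene scavenges hypochlorous acid before it can chlorinate the electron-rich ring.

Step 8
Reactants: 6 1-[4-(benzyloxy)-2-fluoro-6-heptylphenyl]ethan-1-one and 10 2,4-bis(benzyloxy)-6-(2-methoxy-2-oxoethyl)benzoic acid
Product: 12 2,4-bis(benzyloxy)-6-{[7-(benzyloxy)-5-heptyl-4-oxo-4H-chromen-2-yl]methyl}benzoic acid, via 1,3-diketone 11 (not isolated)
Conditions: NaH (4 equiv), THF, 0 → 60 °C; then DMF, 90 °C; aq HCl (pH 3)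
Reagents that add atoms: none
Why: NaH turns 10 into its carboxylate and 6 into its sodium enolate, whose carbon attacks the methyl ester (crossed Claisen condensation) to give 1,3-diketone 11, held as its enolate; in hot DMF the enolate oxygen on C2 adds to the fluorine-bearing ring carbon ortho to the aryl ketone and fluoride leaves from the Meisenheimer complex (intramolecular SNAr). The closest known reaction type is the chromone synthesis from 2-fluoroaryl methyl ketones and esters by Claisen acylation followed by SNAr closure of the 1-(2-fluoroaryl)-1,3-diketone. Ring C closes 6-exo-trig by addition–elimination at the aromatic carbon, and the second diketonate oxygen could reach that carbon only through a four-membered ring. No stereocenter is formed, since C2 is sp2 in 12 and is set in step 10. The step needs C-acylation by the ketone enolate rather than self-condensation of the more acidic arylacetate, which the irreversible deprotonation of 11 should secure under equilibrating conditions, and it needs the diketone to react only at C–F: carrying the benzoic acid as its carboxylate switches off enol-lactone (isocoumarin) and Claisen-type (naphthalenediol) closures onto that carbonyl, and the single fluorine fixes the site of O-arylation.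

Step 9
Reactants: 12 2,4-bis(benzyloxy)-6-{[7-(benzyloxy)-5-heptyl-4-oxo-4H-chromen-2-yl]methyl}benzoic acid
Product: 13 benzyl 2,4-bis(benzyloxy)-6-{[7-(benzyloxy)-5-heptyl-4-oxo-4H-chromen-2-yl]methyl}benzoate
Conditions: BnBr (1.2 equiv), K2CO3, DMF, 20 °C
Reagents that add atoms: benzyl bromide, BrCc1ccccc1
Why: Carboxylate alkylation (SN2 at the benzylic carbon) is insensitive to the two ortho substituents of the acid and gives a neutral, hydrogenolysable ester now that no diketone remains to attack it.

Step 10
Reactants: 13 benzyl 2,4-bis(benzyloxy)-6-{[7-(benzyloxy)-5-heptyl-4-oxo-4H-chromen-2-yl]methyl}benzoate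
Product: 14 benzyl 2,4-bis(benzyloxy)-6-{[(2R)-7-(benzyloxy)-5-heptyl-4-oxo-2-(4,4,5,5-tetramethyl-1,3,2-dioxaborolan-2-yl)-3,4-dihydro-2H-chromen-2-yl]methyl}benzoate
Conditions: B2pin2 (1.5 equiv), CuCl (10 mol%), QuinoxP* (12 mol%; whichever enantiomer delivers (2R)-14), NaOtBu (20 mol%), MeOH (2 equiv), THF, 0 → 20 °C
Reagents that add atoms: bis(pinacolato)diboron, CC1(C)OB(OC1(C)C)B1OC(C)(C)C(C)(C)O1
Why: Proposed new method: a diphosphine-ligated copper boryl, formed from CuCl, NaOtBu and B2pin2, should add across the C2=C3 bond of the chromone (a β-aryloxy enone) with boron going to the β-carbon C2 on the face chosen by the ligand, and methanol should protonate the copper enolate at C3 faster than it can expel the aryloxide, which sets C2 as (R) under catalyst control (the ligand enantiomer with this facial sense is identified by a test reaction); the closest known reaction type is the copper-catalysed enantioselective conjugate borylation of β,β-disubstituted enones to tertiary boronates.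

Step 11
Reactants: 14 benzyl 2,4-bis(benzyloxy)-6-{[(2R)-7-(benzyloxy)-5-heptyl-4-oxo-2-(4,4,5,5-tetramethyl-1,3,2-dioxaborolan-2-yl)-3,4-dihydro-2H-chromen-2-yl]methyl}benzoate
Product: 15 benzyl 2,4-bis(benzyloxy)-6-{[(2R)-7-(benzyloxy)-5-heptyl-2-hydroxy-4-oxo-3,4-dihydro-2H-chromen-2-yl]methyl}benzoate
Conditions: 30% aq H2O2, pH 7 phosphate buffer, THF, 0 °C
Reagents that add atoms: hydrogen peroxide, OO
Why: Boronate oxidation proceeds by 1,2-shift of carbon from boron to oxygen with retention, so the (R)-boronate should give the (R)-hemiketal, and buffering at pH 7 and 0 °C should keep the hemiketal from opening to the diketone.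

Step 12
Reactants: 15 benzyl 2,4-bis(benzyloxy)-6-{[(2R)-7-(benzyloxy)-5-heptyl-2-hydroxy-4-oxo-3,4-dihydro-2H-chromen-2-yl]methyl}benzoate
Product: 16 2-{[(2R)-5-heptyl-2,7-dihydroxy-4-oxo-3,4-dihydro-2H-chromen-2-yl]methyl}-4,6-dihydroxybenzoic acid
Conditions: H2 (1 atm), 10% Pd/C, EtOAc, 20 °C; filter, evaporate below 25 °C
Reagents that add atoms: none
Why: Catalytic hydrogenolysis of the three benzyl ethers and the benzyl ester is neutral and touches neither the C2–O bonds nor the electron-rich aryl ketone, so C2 should stay (R) and the product is obtained by filtration and cold evaporation.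

**Compound list**

1 | 3-bromo-5-fluorophenol | Oc1cc(F)cc(Br)c1 | starting material
2 | 1-(benzyloxy)-3-bromo-5-fluorobenzene | Fc1cc(Br)cc(OCc2ccccc2)c1 | intermediate
3 | 1-(benzyloxy)-3-fluoro-5-heptylbenzene | CCCCCCCc1cc(F)cc(OCc2ccccc2)c1 | intermediate
4 | 5-(benzyloxy)-2-bromo-1-fluoro-3-heptylbenzene | CCCCCCCc1cc(OCc2ccccc2)cc(F)c1Br | intermediate
5 | [4-(benzyloxy)-2-fluoro-6-heptylphenyl]lithium (not isolated) | CCCCCCCc1cc(OCc2ccccc2)cc(F)c1[Li] | intermediate
6 | 1-[4-(benzyloxy)-2-fluoro-6-heptylphenyl]ethan-1-one | CCCCCCCc1cc(OCc2ccccc2)cc(F)c1C(C)=O | intermediate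
7 | methyl 2-(3,5-dihydroxyphenyl)acetate | COC(=O)Cc1cc(O)cc(O)c1 | starting material
8 | methyl 2-[3,5-bis(benzyloxy)phenyl]acetate | COC(=O)Cc1cc(OCc2ccccc2)cc(OCc2ccccc2)c1 | intermediate
9 | methyl 2-[3,5-bis(benzyloxy)-2-formylphenyl]acetate | COC(=O)Cc1cc(OCc2ccccc2)cc(OCc2ccccc2)c1C=O | intermediate
10 | 2,4-bis(benzyloxy)-6-(2-methoxy-2-oxoethyl)benzoic acid | COC(=O)Cc1cc(OCc2ccccc2)cc(OCc2ccccc2)c1C(=O)O | intermediate
11 | 2,4-bis(benzyloxy)-6-{4-[4-(benzyloxy)-2-fluoro-6-heptylphenyl]-2,4-dioxobutyl}benzoic acid (not isolated; present as its disodium salt) | CCCCCCCc1cc(OCc2ccccc2)cc(F)c1C(=O)CC(=O)Cc1cc(OCc2ccccc2)cc(OCc2ccccc2)c1C(=O)O | intermediate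
12 | 2,4-bis(benzyloxy)-6-{[7-(benzyloxy)-5-heptyl-4-oxo-4H-chromen-2-yl]methyl}benzoic acid | CCCCCCCc1cc(OCc2ccccc2)cc2c1C(=O)C=C(Cc1cc(OCc3ccccc3)cc(OCc3ccccc3)c1C(=O)O)O2 | intermediate
13 | benzyl 2,4-bis(benzyloxy)-6-{[7-(benzyloxy)-5-heptyl-4-oxo-4H-chromen-2-yl]methyl}benzoate | CCCCCCCc1cc(OCc2ccccc2)cc2c1C(=O)C=C(Cc1cc(OCc3ccccc3)cc(OCc3ccccc3)c1C(=O)OCc1ccccc1)O2 | intermediate
14 | benzyl 2,4-bis(benzyloxy)-6-{[(2R)-7-(benzyloxy)-5-heptyl-4-oxo-2-(4,4,5,5-tetramethyl-1,3,2-dioxaborolan-2-yl)-3,4-dihydro-2H-chromen-2-yl]methyl}benzoate | CCCCCCCc1cc(OCc2ccccc2)cc2c1C(=O)C[C@@](B3OC(C)(C)C(C)(C)O3)(Cc1cc(OCc3ccccc3)cc(OCc3ccccc3)c1C(=O)OCc1ccccc1)O2 | intermediate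
15 | benzyl 2,4-bis(benzyloxy)-6-{[(2R)-7-(benzyloxy)-5-heptyl-2-hydroxy-4-oxo-3,4-dihydro-2H-chromen-2-yl]methyl}benzoate | CCCCCCCc1cc(OCc2ccccc2)cc2c1C(=O)C[C@@](O)(Cc1cc(OCc3ccccc3)cc(OCc3ccccc3)c1C(=O)OCc1ccccc1)O2 | intermediate
16 | 2-{[(2R)-5-heptyl-2,7-dihydroxy-4-oxo-3,4-dihydro-2H-chromen-2-yl]methyl}-4,6-dihydroxybenzoic acid | CCCCCCCc1cc(O)cc2c1C(=O)C[C@@](O)(Cc1cc(O)cc(O)c1C(=O)O)O2 | target

**Step count and risks**

Total step count: 12. Longest linear sequence: 9 steps (steps 1–4, then 8–12).

Steps most likely to fail: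

1. Step 10 (labelled proposal). The copper boryl may add too slowly to the vinylogous ester, the copper enolate may expel the aryloxide (ring opening, with loss of enantiopurity), or the ligand may give poor facial selectivity. Fallback with known chemistry, setting out from 13 and coming back at 16: hydrogenolysis of 13 (H2, 10% Pd/C, EtOAc/MeOH) should give 2-[(5-heptyl-7-hydroxy-4-oxo-4H-chromen-2-yl)methyl]-4,6-dihydroxybenzoic acid F1. Aqueous NaOH under argon should open the pyranone by hydroxide addition at C2 and retro-oxa-Michael cleavage, and acidification to pH 3–4 at 0 °C lets the phenol close on the C2 ketone to give racemic 2-[(5-heptyl-2,7-dihydroxy-4-oxo-3,4-dihydro-2H-chromen-2-yl)methyl]-4,6-dihydroxybenzoic acid F2. Preparative chromatography on a chiral stationary phase (supercritical CO2/alcohol, cold) should then give 16, while 2-{[(2S)-5-heptyl-2,7-dihydroxy-4-oxo-3,4-dihydro-2H-chromen-2-yl]methyl}-4,6-dihydroxybenzoic acid F3 is racemised through the open diketone and recycled.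

2. Step 8 (key step). Fluoride displacement by the deprotonated, electron-rich diketone may be too slow, so that retro-Claisen cleavage or intermolecular displacement of fluoride by methoxide takes over; proton transfer to the arylacetate may also stall the acylation. Fallback setting out from 6 (with 10) and coming back at 12, in which the O–aryl bond is made first on the neutral, better activated ketone and the ring is closed by hemiketalisation and dehydration instead of SNAr: KOH in DMSO/water at 100 °C should convert 6 into 1-[4-(benzyloxy)-2-heptyl-6-hydroxyphenyl]ethan-1-one F4. Claisen condensation of the dianion of F4 with 10 (NaH, THF, 60 °C), the classical entry to 2-benzylchromones from 2-hydroxyacetophenones, should give after acidification racemic 2,4-bis(benzyloxy)-6-{[7-(benzyloxy)-5-heptyl-2-hydroxy-4-oxo-3,4-dihydro-2H-chromen-2-yl]methyl}benzoic acid F5. Acetic acid with catalytic H2SO4 at 20 °C should dehydrate F5 to 12.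

3. Step 11. The hemiketal set free in the aqueous oxidation may open to the diketone and reclose without control (erosion of enantiopurity), or it may dehydrate back to chromone 13 on work-up or chromatography. Fallback setting out from 14 and coming back at 16, in which the order of unveiling is reversed so that C2 stays a configurationally fixed C–B center until the last operation: hydrogenolysis of 14 (H2, 10% Pd/C, EtOAc) should give 2-{[(2R)-5-heptyl-7-hydroxy-4-oxo-2-(4,4,5,5-tetramethyl-1,3,2-dioxaborolan-2-yl)-3,4-dihydro-2H-chromen-2-yl]methyl}-4,6-dihydroxybenzoic acid F6. Oxidation of F6 with anhydrous trimethylamine N-oxide in THF (retentive 1,2-shift, no water and no base stronger than trimethylamine), followed by a brief wash at pH 4–5 to cleave the borate ester, should give 16 directly.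

**Further compounds**

F1 | step 10 | 2-[(5-heptyl-7-hydroxy-4-oxo-4H-chromen-2-yl)methyl]-4,6-dihydroxybenzoic acid | CCCCCCCc1cc(O)cc2c1C(=O)C=C(Cc1cc(O)cc(O)c1C(=O)O)O2
F2 | step 10 | racemic 2-[(5-heptyl-2,7-dihydroxy-4-oxo-3,4-dihydro-2H-chromen-2-yl)methyl]-4,6-dihydroxybenzoic acid | CCCCCCCc1cc(O)cc2c1C(=O)CC(O)(Cc1cc(O)cc(O)c1C(=O)O)O2
F3 | step 10 | 2-{[(2S)-5-heptyl-2,7-dihydroxy-4-oxo-3,4-dihydro-2H-chromen-2-yl]methyl}-4,6-dihydroxybenzoic acid | CCCCCCCc1cc(O)cc2c1C(=O)C[C@](O)(Cc1cc(O)cc(O)c1C(=O)O)O2
F4 | step 8 | 1-[4-(benzyloxy)-2-heptyl-6-hydroxyphenyl]ethan-1-one | CCCCCCCc1cc(OCc2ccccc2)cc(O)c1C(C)=O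
F5 | step 8 | racemic 2,4-bis(benzyloxy)-6-{[7-(benzyloxy)-5-heptyl-2-hydroxy-4-oxo-3,4-dihydro-2H-chromen-2-yl]methyl}benzoic acid | CCCCCCCc1cc(OCc2ccccc2)cc2c1C(=O)CC(O)(Cc1cc(OCc3ccccc3)cc(OCc3ccccc3)c1C(=O)O)O2
F6 | step 11 | 2-{[(2R)-5-heptyl-7-hydroxy-4-oxo-2-(4,4,5,5-tetramethyl-1,3,2-dioxaborolan-2-yl)-3,4-dihydro-2H-chromen-2-yl]methyl}-4,6-dihydroxybenzoic acid | CCCCCCCc1cc(O)cc2c1C(=O)C[C@@](B3OC(C)(C)C(C)(C)O3)(Cc1cc(O)cc(O)c1C(=O)O)O2
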